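**Strategy.** The ten-membered carbocycle is not made by macrocyclisation but by a four-atom ring expansion: an anionic oxy-Cope rearrangement of a cis-1-vinyl-2-(alk-1-en-2-yl)cyclohexan-1-olate, whose enolate is trapped as the C10 enol triflate. The step exploits the 1,5-diene C10=C1–C2–C3–C4=C5 of the cyclodecadiene and the fact that C10 carries an oxygenated carbon (C14): one operation cleaves C5–C10, forms C2–C3, and fixes both trisubstituted alkene geometries (C1=C10 ring-cis, C4=C5 ring-trans) from cyclohexane stereochemistry, leaving a handle for C14. The precursor is a cyclohexanol bearing C7/C8 (7R,8S) already, assembled from meso cyclohexa-1,4-diene dioxide by two trans-diaxial oxirane openings.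

Key step: step 12

Remark: germacrane numbering is used in the reasoning for all intermediates (ring C1–C10, lactone C11–C13, C14 on C10, C15 on C4). The target is read as 7R,8S (trans-fused lactone), 1(10)E (C9 and C2 cis on the ring) and 4Z (C3 and C6 trans on the ring).

Remark: cyclohexa-1,4-diene, 2-bromoprop-2-en-1-ol, ethyl 2-(hydroxymethyl)acrylate and (tributylstannyl)methanol are taken as commercial.

**Step 1**
Reactants: 1 cyclohexa-1,4-diene
Product: 2 anti-4,8-dioxatricyclo[5.1.0.0(3,5)]octane (meso trans-diepoxide)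
Conditions: mCPBA (2.3 equiv), NaHCO3, CH2Cl2, 0 °C to rt; crystallisation
Reagents that add atoms: meta-chloroperoxybenzoic acid, OOC(=O)c1cccc(Cl)c1
Why: Prilezhaev epoxidation, in which the second oxirane should form mainly anti to the first (dipole and steric bias), the minor syn isomer being removed by crystallisation.

**Step 2**
Reactants: 3 2-bromoprop-2-en-1-ol
Product: 4 [(2-bromoprop-2-en-1-yl)oxy](tert-butyl)dimethylsilane
Conditions: TBSCl, imidazole, CH2Cl2, 0 °C to rt
Reagents that add atoms: tert-butyldimethylsilyl chloride, CC(C)(C)[Si](C)(C)Cl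
Why: Standard silylation of a primary allylic alcohol.

**Step 3**
Reactants: 2 anti-diepoxide; 4 bromoallyl silyl ether
Product: 6 rac-(1S*,3S*,4R*,6R*)-4-{3-[(tert-butyldimethylsilyl)oxy]prop-1-en-2-yl}-7-oxabicyclo[4.1.0]heptan-3-ol, via alkenyllithium 5 (not isolated)
Conditions: 4, t-BuLi (2.0 equiv), Et2O, −78 °C; then 2 (3 equiv), BF3·OEt2, −78 °C; H2O
Reagents that add atoms: none
Why: Bromine–lithium exchange followed by Lewis-acid-assisted SN2 opening of one oxirane of 2 (its four oxirane carbons are equivalent; excess 2 suppresses double opening), with inversion at the attacked carbon so that the alkenyl group (C7) ends trans to the new hydroxyl (C8); the product is racemic and the low temperature should suppress O-to-C silyl migration in 5.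

**Step 4**
Reactants: 6 racemic epoxy alcohol
Product: 7 (1S,3S,4R,6R)-4-{3-[(tert-butyldimethylsilyl)oxy]prop-1-en-2-yl}-7-oxabicyclo[4.1.0]heptan-3-ol
Conditions: Burkholderia cepacia lipase (immobilised), vinyl acetate, MTBE, 30 °C, to just over half conversion; chromatography
Reagents that add atoms: none
Why: Lipase-catalysed kinetic resolution by enantioselective transesterification, in which the empirical model for secondary alcohols predicts acetylation of the (8R)-enantiomer and recovery of the required (8S)-alcohol; no stereocentre is created.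

**Step 5**
Reactants: 7 epoxy alcohol
Product: 8 tert-butyl{[(1S,3S,4R,6R)-4-{3-[(tert-butyldimethylsilyl)oxy]prop-1-en-2-yl}-7-oxabicyclo[4.1.0]heptan-3-yl]oxy}dimethylsilane
Conditions: TBSCl, imidazole, DMF, rt
Reagents that add atoms: tert-butyldimethylsilyl chloride, CC(C)(C)[Si](C)(C)Cl
Why: Mild silylation that leaves the oxirane untouched and blocks the C8 oxygen against transannular attack in the next opening.

**Step 6**
Reactants: 3 2-bromoprop-2-en-1-ol
Product: 9 1-{[(2-bromoprop-2-en-1-yl)oxy]methyl}-4-methoxybenzene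
Conditions: NaH, PMBCl, Bu4NI (cat.), THF, 0 °C to rt
Reagents that add atoms: 4-methoxybenzyl chloride, COc1ccc(CCl)cc1
Why: Williamson etherification of the alkoxide with a benzylic chloride.

**Step 7**
Reactants: 8 silyl-protected epoxide; 9 bromoallyl PMB ether
Product: 11 (1S,2R,4R,5S)-5-[(tert-butyldimethylsilyl)oxy]-4-{3-[(tert-butyldimethylsilyl)oxy]prop-1-en-2-yl}-2-{3-[(4-methoxybenzyl)oxy]prop-1-en-2-yl}cyclohexan-1-ol, via alkenyllithium 10 (not isolated)
Conditions: 9, t-BuLi (2.0 equiv), Et2O, −78 °C; then 8, BF3·OEt2, −78 °C; H2O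
Reagents that add atoms: none
Why: Lewis-acid-assisted SN2 oxirane opening, in which the trans-diaxial opening rule directs attack to C5 because only that mode passes through a chair keeping the C7 alkenyl and C8 silyloxy groups equatorial; this sets C5 (alkenyl anti to the C7 alkenyl, syn to C8–O) and C10–OH trans to it.

**Step 8**
Reactants: 11 cyclohexanol
Product: 12 (2R,4R,5S)-5-[(tert-butyldimethylsilyl)oxy]-4-{3-[(tert-butyldimethylsilyl)oxy]prop-1-en-2-yl}-2-{3-[(4-methoxybenzyl)oxy]prop-1-en-2-yl}cyclohexan-1-one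
Conditions: Dess–Martin periodinane, NaHCO3, CH2Cl2, 0 °C; used at once
Reagents that add atoms: none
Why: Buffered Dess–Martin oxidation is neutral enough to leave the epimerisable C5 centre, the β,γ-unsaturation and the β-silyloxy group intact.

**Step 9**
Reactants: 12 ketone
Product: 13 tert-butyl{[(1S,2R,4S)-5-ethylidene-4-{3-[(4-methoxybenzyl)oxy]prop-1-en-2-yl}-2-{3-[(tert-butyldimethylsilyl)oxy]prop-1-en-2-yl}cyclohexyl]oxy}dimethylsilane (E/Z mixture)
Conditions: EtPPh3Br, KHMDS, THF, −78 °C; then 12, −78 to 0 °C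
Reagents that add atoms: ethyltriphenylphosphonium bromide, CC[P+](c1ccccc1)(c1ccccc1)c1ccccc1.[Br-]
Why: Wittig olefination with an unstabilised ylide at low temperature, where carbonyl addition should outrun enolisation; the E/Z ratio is irrelevant because C1 becomes sp2 again in step 11.

**Step 10**
Reactants: 13 ethylidenecyclohexane
Product: 14 tert-butyl{[(3S,4R,6R,7S)-2-methyl-4-{3-[(4-methoxybenzyl)oxy]prop-1-en-2-yl}-6-{3-[(tert-butyldimethylsilyl)oxy]prop-1-en-2-yl}-1-oxaspiro[2.5]octan-7-yl]oxy}dimethylsilane (C2 epimers)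
Conditions: mCPBA (1.05 equiv), NaHCO3, CH2Cl2, −20 to 0 °C
Reagents that add atoms: meta-chloroperoxybenzoic acid, OOC(=O)c1cccc(Cl)c1
Why: Prilezhaev epoxidation, chemoselective for the only trisubstituted alkene (the 1,1-disubstituted alkenes carry deactivating allylic oxygen); the peracid should attack anti to the C5 alkenyl group, held axial by A(1,3) strain and the equatorial C7/C8 groups, so the C10–O bond forms trans to the C5 side chain.

**Step 11**
Reactants: 14 spiro-epoxide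
Product: 17 (1R,2R,4R,5S)-5-[(tert-butyldimethylsilyl)oxy]-1-ethenyl-2-{3-[(4-methoxybenzyl)oxy]prop-1-en-2-yl}-4-{3-[(tert-butyldimethylsilyl)oxy]prop-1-en-2-yl}cyclohexan-1-ol, via hydroxy selenide 15 (not isolated), via selenoxide 16 (not isolated)
Conditions: (PhSe)2, NaBH4, EtOH, reflux; then THF, 30% H2O2, pyridine, 0 °C to rt
Reagents that add atoms: none
Why: Organoselenium epoxide-to-allylic-alcohol transposition, in which the selenide opens the oxirane at the less hindered C1 (the C10–O bond and its configuration are untouched) and the selenoxide can only syn-eliminate toward the methyl group; the result is the carbinol with vinyl cis and hydroxyl trans to the C5 alkenyl group.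

**Step 12**
Reactants: 17 divinylcyclohexanol
Product: 20 (1E,5Z,8R,9S)-9-[(tert-butyldimethylsilyl)oxy]-8-{3-[(tert-butyldimethylsilyl)oxy]prop-1-en-2-yl}-5-{[(4-methoxybenzyl)oxy]methyl}cyclodeca-1,5-dien-1-yl trifluoromethanesulfonate, via potassium alkoxide 18 (not isolated), via potassium enolate 19 (not isolated)
Conditions: KH (1.5 equiv), 18-crown-6, THF, 0 to 40 °C; then PhNTf2, −78 to 0 °C
Reagents that add atoms: N-phenylbis(trifluoromethanesulfonimide), FC(F)(F)S(=O)(=O)N(c1ccccc1)S(=O)(=O)C(F)(F)F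
Why: Deprotonation gives alkoxide 18, whose C10 oxyanion accelerates a concerted [3,3]-sigmatropic shift of the 1,5-diene C2=C1–C10–C5–C4=C3, breaking the ring bond C5–C10 as C2–C3 forms, and the resulting potassium enolate 19 is O-sulfonylated in the same flask with retention of its geometry. The closest known reaction type is the anionic oxy-Cope ring expansion of 1,2-dialkenylcyclohexanols to cyclodec-5-enones with in situ trapping of the enolate. The ten-membered ring is not closed end to end but arises by four-atom ring expansion of the cyclohexane through a chair-like six-centre transition state. No stereocentre is created (C7 and C8 are spectators); the two alkene geometries are set by the chair, in which C6 is pseudo-equatorial (ring-trans C4=C5, 4Z) and C9 is pseudo-axial with the oxyanion pseudo-equatorial (enolate with C9 cis to C2, 1(10)E after triflation). The step needs reaction through this one chair rather than a boat or the ring-flipped chair, which the substrate secures: the cyclohexane chair with the C7 and C8 groups equatorial places the cis-related C5 alkenyl (axial) and C10 vinyl (equatorial) groups gauche for overlap, whereas the flipped chair suffers a syn-diaxial vinyl/OTBS clash. It also needs triflation to outrun proton transfer in the enolate, which is addressed by adding PhNTf2 at −78 °C as soon as the alkoxide is consumed.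

**Step 13**
Reactants: 20 enol triflate
Product: 21 [(1E,5Z,8R,9S)-9-[(tert-butyldimethylsilyl)oxy]-8-{3-[(tert-butyldimethylsilyl)oxy]prop-1-en-2-yl}-5-{[(4-methoxybenzyl)oxy]methyl}cyclodeca-1,5-dien-1-yl]methanol
Conditions: Bu3SnCH2OH, Pd(PPh3)4 (5 mol %), LiCl, 1,4-dioxane, 70 °C
Reagents that add atoms: (tributylstannyl)methanol, OC[Sn](CCCC)(CCCC)CCCC
Why: Migita–Kosugi–Stille coupling transfers the hydroxymethyl group (C14) to C10 with retention of the enol triflate geometry, so C14 ends trans to C2.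

**Step 14**
Reactants: 21 allylic alcohol
Product: 22 [(1E,5Z,8R,9S)-9-[(tert-butyldimethylsilyl)oxy]-8-{3-[(tert-butyldimethylsilyl)oxy]prop-1-en-2-yl}-5-{[(4-methoxybenzyl)oxy]methyl}cyclodeca-1,5-dien-1-yl]methyl acetate
Conditions: Ac2O, pyridine, DMAP (cat.), CH2Cl2, 0 °C
Reagents that add atoms: acetic anhydride, CC(=O)OC(C)=O
Why: Standard acylation of the only free hydroxyl installs the C14 acetate of the target.

**Step 15**
Reactants: 22 bis-silyl ether
Product: 23 [(1E,5Z,8R,9S)-9-hydroxy-8-(3-hydroxyprop-1-en-2-yl)-5-{[(4-methoxybenzyl)oxy]methyl}cyclodeca-1,5-dien-1-yl]methyl acetate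
Conditions: HF·pyridine, pyridine, THF, 0 °C to rt
Reagents that add atoms: none
Why: Buffered fluoride desilylation frees the C8 and C12 hydroxyls while the acetate, the PMB ether and the acid-sensitive 1,5-diene should survive.

**Step 16**
Reactants: 23 diol
Product: 26 {(3aR,5Z,9E,11aS)-6-{[(4-methoxybenzyl)oxy]methyl}-3-methylidene-2-oxo-2,3,3a,4,7,8,11,11a-octahydrocyclodeca[b]furan-10-yl}methyl acetate, via enal 24 (not isolated), via lactol 25 (not isolated)
Conditions: activated MnO2 (excess), CH2Cl2, rt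
Reagents that add atoms: none
Why: MnO2 oxidative lactonisation, in which the allylic C12 alcohol gives the enal, the C8 hydroxyl closes the lactol and a second oxidation gives the α-methylene-γ-butyrolactone; C7 and C8 are not touched, so the trans ring fusion is retained.

**Step 17**
Reactants: 26 PMB ether
Product: 27 [(3aR,5Z,9E,11aS)-6-(hydroxymethyl)-3-methylidene-2-oxo-2,3,3a,4,7,8,11,11a-octahydrocyclodeca[b]furan-10-yl]methyl acetate
Conditions: DDQ, CH2Cl2/pH 7 buffer (10:1), 0 °C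
Reagents that add atoms: none
Why: Oxidative cleavage of the p-methoxybenzyl ether under neutral conditions that the acetate and the α-methylene lactone tolerate.

**Step 18**
Reactants: 28 ethyl 2-(hydroxymethyl)prop-2-enoate
Product: 29 ethyl 2-{[(tert-butyldimethylsilyl)oxy]methyl}prop-2-enoate
Conditions: TBSCl, imidazole, CH2Cl2, 0 °C to rt
Reagents that add atoms: tert-butyldimethylsilyl chloride, CC(C)(C)[Si](C)(C)Cl
Why: Standard silylation masks the hydroxyl that would otherwise compete in the esterification.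

**Step 19**
Reactants: 29 silyloxy ester
Product: 30 2-{[(tert-butyldimethylsilyl)oxy]methyl}prop-2-enoic acid
Conditions: LiOH, THF/H2O, 0 °C; 1 M HCl to pH 4
Reagents that add atoms: lithium hydroxide (aqueous), [Li+].[OH-]
Why: Saponification of the ethyl ester at 0 °C, under which the primary silyl ether should persist.

**Step 20**
Reactants: 27 allylic alcohol; 30 acid
Product: 31 {(3aR,5Z,9E,11aS)-10-[(acetyloxy)methyl]-3-methylidene-2-oxo-2,3,3a,4,7,8,11,11a-octahydrocyclodeca[b]furan-6-yl}methyl 2-{[(tert-butyldimethylsilyl)oxy]methyl}prop-2-enoate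
Conditions: EDC·HCl, DMAP (cat.), CH2Cl2, 0 °C to rt
Reagents that add atoms: none
Why: Steglich-type carbodiimide esterification of the primary allylic C15 alcohol.

**Step 21**
Reactants: 31 silyl ether
Product: 32 {(3aR,5Z,9E,11aS)-10-[(acetyloxy)methyl]-3-methylidene-2-oxo-2,3,3a,4,7,8,11,11a-octahydrocyclodeca[b]furan-6-yl}methyl 2-(hydroxymethyl)prop-2-enoate (CNP0126545.1)
Conditions: HF·pyridine, pyridine, THF, 0 °C
Reagents that add atoms: none
Why: Buffered fluoride desilylation releases the hydroxymethyl acrylate without touching the two esters or the lactone.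

**Compound list**

1 | cyclohexa-1,4-diene | C1=CCC=CC1 | starting material
2 | anti-4,8-dioxatricyclo[5.1.0.0(3,5)]octane (meso) | [C@@H]12C[C@H]3O[C@H]3C[C@@H]1O2 | intermediate
3 | 2-bromoprop-2-en-1-ol | OCC(Br)=C | starting material
4 | [(2-bromoprop-2-en-1-yl)oxy](tert-butyl)dimethylsilane | C=C(Br)CO[Si](C)(C)C(C)(C)C | intermediate
5 | {3-[(tert-butyldimethylsilyl)oxy]prop-1-en-2-yl}lithium | [Li]C(=C)CO[Si](C)(C)C(C)(C)C | intermediate
6 | rac-(1S*,3S*,4R*,6R*)-4-{3-[(tert-butyldimethylsilyl)oxy]prop-1-en-2-yl}-7-oxabicyclo[4.1.0]heptan-3-ol (racemate; one enantiomer drawn) | [C@@H]12C[C@H](C(=C)CO[Si](C)(C)C(C)(C)C)[C@@H](O)C[C@@H]1O2 | intermediate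
7 | (1S,3S,4R,6R)-4-{3-[(tert-butyldimethylsilyl)oxy]prop-1-en-2-yl}-7-oxabicyclo[4.1.0]heptan-3-ol | [C@@H]12C[C@H](C(=C)CO[Si](C)(C)C(C)(C)C)[C@@H](O)C[C@@H]1O2 | intermediate
8 | tert-butyl{[(1S,3S,4R,6R)-4-{3-[(tert-butyldimethylsilyl)oxy]prop-1-en-2-yl}-7-oxabicyclo[4.1.0]heptan-3-yl]oxy}dimethylsilane | [C@@H]12C[C@H](C(=C)CO[Si](C)(C)C(C)(C)C)[C@@H](O[Si](C)(C)C(C)(C)C)C[C@@H]1O2 | intermediate
9 | 1-{[(2-bromoprop-2-en-1-yl)oxy]methyl}-4-methoxybenzene | C=C(Br)COCc1ccc(OC)cc1 | intermediate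
10 | {3-[(4-methoxybenzyl)oxy]prop-1-en-2-yl}lithium | [Li]C(=C)COCc1ccc(OC)cc1 | intermediate
11 | (1S,2R,4R,5S)-5-[(tert-butyldimethylsilyl)oxy]-4-{3-[(tert-butyldimethylsilyl)oxy]prop-1-en-2-yl}-2-{3-[(4-methoxybenzyl)oxy]prop-1-en-2-yl}cyclohexan-1-ol | [C@H]1(C(=C)COCc2ccc(OC)cc2)C[C@H](C(=C)CO[Si](C)(C)C(C)(C)C)[C@@H](O[Si](C)(C)C(C)(C)C)C[C@@H]1O | intermediate
12 | (2R,4R,5S)-5-[(tert-butyldimethylsilyl)oxy]-4-{3-[(tert-butyldimethylsilyl)oxy]prop-1-en-2-yl}-2-{3-[(4-methoxybenzyl)oxy]prop-1-en-2-yl}cyclohexan-1-one | [C@H]1(C(=C)COCc2ccc(OC)cc2)C[C@H](C(=C)CO[Si](C)(C)C(C)(C)C)[C@@H](O[Si](C)(C)C(C)(C)C)CC1=O | intermediate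
13 | tert-butyl{[(1S,2R,4S)-5-ethylidene-4-{3-[(4-methoxybenzyl)oxy]prop-1-en-2-yl}-2-{3-[(tert-butyldimethylsilyl)oxy]prop-1-en-2-yl}cyclohexyl]oxy}dimethylsilane (E/Z mixture) | [C@H]1(C(=C)COCc2ccc(OC)cc2)C[C@H](C(=C)CO[Si](C)(C)C(C)(C)C)[C@@H](O[Si](C)(C)C(C)(C)C)CC1=CC | intermediate
14 | tert-butyl{[(3S,4R,6R,7S)-2-methyl-4-{3-[(4-methoxybenzyl)oxy]prop-1-en-2-yl}-6-{3-[(tert-butyldimethylsilyl)oxy]prop-1-en-2-yl}-1-oxaspiro[2.5]octan-7-yl]oxy}dimethylsilane (C2 epimers) | [C@H]1(C(=C)COCc2ccc(OC)cc2)C[C@H](C(=C)CO[Si](C)(C)C(C)(C)C)[C@@H](O[Si](C)(C)C(C)(C)C)C[C@]13OC3C | intermediate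
15 | (1S,2R,4R,5S)-5-[(tert-butyldimethylsilyl)oxy]-4-{3-[(tert-butyldimethylsilyl)oxy]prop-1-en-2-yl}-2-{3-[(4-methoxybenzyl)oxy]prop-1-en-2-yl}-1-[1-(phenylselanyl)ethyl]cyclohexan-1-ol (side-chain epimers) | [C@H]1(C(=C)COCc2ccc(OC)cc2)C[C@H](C(=C)CO[Si](C)(C)C(C)(C)C)[C@@H](O[Si](C)(C)C(C)(C)C)C[C@@]1(O)C(C)[Se]c1ccccc1 | intermediate
16 | selenoxide of 15, 1-[1-(benzeneseleninyl)ethyl]cyclohexan-1-ol with the ring configuration of 15 | [C@H]1(C(=C)COCc2ccc(OC)cc2)C[C@H](C(=C)CO[Si](C)(C)C(C)(C)C)[C@@H](O[Si](C)(C)C(C)(C)C)C[C@@]1(O)C(C)[Se](=O)c1ccccc1 | intermediate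
17 | (1R,2R,4R,5S)-5-[(tert-butyldimethylsilyl)oxy]-1-ethenyl-2-{3-[(4-methoxybenzyl)oxy]prop-1-en-2-yl}-4-{3-[(tert-butyldimethylsilyl)oxy]prop-1-en-2-yl}cyclohexan-1-ol | [C@H]1(C(=C)COCc2ccc(OC)cc2)C[C@H](C(=C)CO[Si](C)(C)C(C)(C)C)[C@@H](O[Si](C)(C)C(C)(C)C)C[C@@]1(O)C=C | intermediate
18 | potassium alkoxide of 17 | [C@H]1(C(=C)COCc2ccc(OC)cc2)C[C@H](C(=C)CO[Si](C)(C)C(C)(C)C)[C@@H](O[Si](C)(C)C(C)(C)C)C[C@@]1([O-])C=C.[K+] | intermediate
19 | potassium (1E,5Z,8R,9S)-9-[(tert-butyldimethylsilyl)oxy]-8-{3-[(tert-butyldimethylsilyl)oxy]prop-1-en-2-yl}-5-{[(4-methoxybenzyl)oxy]methyl}cyclodeca-1,5-dien-1-olate | COc1ccc(COC/C2=C\C[C@H](C(=C)CO[Si](C)(C)C(C)(C)C)[C@@H](O[Si](C)(C)C(C)(C)C)C/C([O-])=C\CC2)cc1.[K+] | intermediate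
20 | (1E,5Z,8R,9S)-9-[(tert-butyldimethylsilyl)oxy]-8-{3-[(tert-butyldimethylsilyl)oxy]prop-1-en-2-yl}-5-{[(4-methoxybenzyl)oxy]methyl}cyclodeca-1,5-dien-1-yl trifluoromethanesulfonate | COc1ccc(COC/C2=C\C[C@H](C(=C)CO[Si](C)(C)C(C)(C)C)[C@@H](O[Si](C)(C)C(C)(C)C)C/C(OS(=O)(=O)C(F)(F)F)=C\CC2)cc1 | intermediate
21 | [(1E,5Z,8R,9S)-9-[(tert-butyldimethylsilyl)oxy]-8-{3-[(tert-butyldimethylsilyl)oxy]prop-1-en-2-yl}-5-{[(4-methoxybenzyl)oxy]methyl}cyclodeca-1,5-dien-1-yl]methanol | COc1ccc(COC/C2=C\C[C@H](C(=C)CO[Si](C)(C)C(C)(C)C)[C@@H](O[Si](C)(C)C(C)(C)C)C/C(CO)=C\CC2)cc1 | intermediate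
22 | [(1E,5Z,8R,9S)-9-[(tert-butyldimethylsilyl)oxy]-8-{3-[(tert-butyldimethylsilyl)oxy]prop-1-en-2-yl}-5-{[(4-methoxybenzyl)oxy]methyl}cyclodeca-1,5-dien-1-yl]methyl acetate | COc1ccc(COC/C2=C\C[C@H](C(=C)CO[Si](C)(C)C(C)(C)C)[C@@H](O[Si](C)(C)C(C)(C)C)C/C(COC(C)=O)=C\CC2)cc1 | intermediate
23 | [(1E,5Z,8R,9S)-9-hydroxy-8-(3-hydroxyprop-1-en-2-yl)-5-{[(4-methoxybenzyl)oxy]methyl}cyclodeca-1,5-dien-1-yl]methyl acetate | COc1ccc(COC/C2=C\C[C@H](C(=C)CO)[C@@H](O)C/C(COC(C)=O)=C\CC2)cc1 | intermediate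
24 | [(1E,5Z,8R,9S)-9-hydroxy-5-{[(4-methoxybenzyl)oxy]methyl}-8-(3-oxoprop-1-en-2-yl)cyclodeca-1,5-dien-1-yl]methyl acetate | COc1ccc(COC/C2=C\C[C@H](C(=C)C=O)[C@@H](O)C/C(COC(C)=O)=C\CC2)cc1 | intermediate
25 | {(3aR,5Z,9E,11aS)-2-hydroxy-6-{[(4-methoxybenzyl)oxy]methyl}-3-methylidene-2,3,3a,4,7,8,11,11a-octahydrocyclodeca[b]furan-10-yl}methyl acetate (lactol epimers) | COc1ccc(COC/C2=C\C[C@@H]3C(=C)C(O)O[C@H]3C/C(COC(C)=O)=C\CC2)cc1 | intermediate
26 | {(3aR,5Z,9E,11aS)-6-{[(4-methoxybenzyl)oxy]methyl}-3-methylidene-2-oxo-2,3,3a,4,7,8,11,11a-octahydrocyclodeca[b]furan-10-yl}methyl acetate | COc1ccc(COC/C2=C\C[C@@H]3C(=C)C(=O)O[C@H]3C/C(COC(C)=O)=C\CC2)cc1 | intermediate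
27 | [(3aR,5Z,9E,11aS)-6-(hydroxymethyl)-3-methylidene-2-oxo-2,3,3a,4,7,8,11,11a-octahydrocyclodeca[b]furan-10-yl]methyl acetate | OC/C1=C\C[C@@H]2C(=C)C(=O)O[C@H]2C/C(COC(C)=O)=C\CC1 | intermediate
28 | ethyl 2-(hydroxymethyl)prop-2-enoate | C=C(CO)C(=O)OCC | starting material
29 | ethyl 2-{[(tert-butyldimethylsilyl)oxy]methyl}prop-2-enoate | C=C(CO[Si](C)(C)C(C)(C)C)C(=O)OCC | intermediate
30 | 2-{[(tert-butyldimethylsilyl)oxy]methyl}prop-2-enoic acid | C=C(CO[Si](C)(C)C(C)(C)C)C(=O)O | intermediate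
31 | {(3aR,5Z,9E,11aS)-10-[(acetyloxy)methyl]-3-methylidene-2-oxo-2,3,3a,4,7,8,11,11a-octahydrocyclodeca[b]furan-6-yl}methyl 2-{[(tert-butyldimethylsilyl)oxy]methyl}prop-2-enoate | C=C(CO[Si](C)(C)C(C)(C)C)C(=O)OC/C1=C\C[C@@H]2C(=C)C(=O)O[C@H]2C/C(COC(C)=O)=C\CC1 | intermediate
32 | {(3aR,5Z,9E,11aS)-10-[(acetyloxy)methyl]-3-methylidene-2-oxo-2,3,3a,4,7,8,11,11a-octahydrocyclodeca[b]furan-6-yl}methyl 2-(hydroxymethyl)prop-2-enoate (CNP0126545.1) | C=C(CO)C(=O)OC/C1=C\C[C@@H]2C(=C)C(=O)O[C@H]2C/C(COC(C)=O)=C\CC1 | target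

**Count.** Total step count: 21. Longest linear sequence: 17 steps (1, 3, 4, 5, 7 to 17, 20, 21); steps 2, 6, 18 and 19 prepare side components.

**Steps most likely to fail**

1. Step 12 (key step). The tertiary homoallylic alkoxide may fragment instead of rearranging, the rearrangement may pass through a boat or the flipped chair and give the wrong alkene geometry, or proton transfer within the potassium enolate may precede the slow O-sulfonylation (regio-scrambling and β-elimination of the C8 silyloxide). Fallback, which decouples the sigmatropic shift from the sulfonylation: setting out from 17, the rearrangement is run as before but the enolate is quenched at −78 °C with Me3SiCl/Et3N, a much faster O-trapping, to give the isolable trimethylsilyl enol ether F1, whose geometry can be checked; MeLi (THF, 0 °C) then regenerates the enolate regio- and stereospecifically as the lithium enolate F2, which is triflated with Comins' reagent at −78 °C and returns to the route at 20.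

2. Step 9. The basic ylide may enolise ketone 12, which would epimerise C5 (loss of the axial alkenyl configuration on which steps 10 and 12 depend) or expel the C8 silyloxide by E1cB elimination. Fallback, which avoids basic olefination and the ethylidene intermediate: setting out from 12, non-basic Lombardo methylenation (Zn, CH2Br2, TiCl4, THF) gives the exocyclic methylene compound F3; dimethyldioxirane, again attacking anti to the axial C5 group, gives the terminal spiro-oxirane F4; dimethylsulfonium methylide (Me3S+ I−, n-BuLi, THF) homologates this oxirane by one carbon directly to the vinyl carbinol and returns to the route at 17, bypassing 13 to 16.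

3. Step 13. The alkenyl–palladium intermediate may insert transannularly into the nearby C4=C5 alkene (Heck-type cyclisation) before the slow tin-to-palladium transfer, or the medium-ring diene may rearrange on heating. Fallback, which replaces transmetalation by a fast CO insertion: setting out from 20, palladium-catalysed methoxycarbonylation (Pd(OAc)2, dppp, CO 1 atm, MeOH, Et3N, DMF, 40 °C) gives the methyl enoate F5, and DIBAL-H (CH2Cl2, −78 °C) reduces it to the allylic alcohol, returning to the route at 21.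

**Further compounds**

F1 | step 12 | tert-butyl{[(1S,2R,4Z,8E)-4-{[(4-methoxybenzyl)oxy]methyl}-2-{3-[(tert-butyldimethylsilyl)oxy]prop-1-en-2-yl}-8-[(trimethylsilyl)oxy]cyclodeca-4,8-dien-1-yl]oxy}dimethylsilane (trimethylsilyl enol ether of the ring-expanded ketone) | COc1ccc(COC/C2=C\C[C@H](C(=C)CO[Si](C)(C)C(C)(C)C)[C@@H](O[Si](C)(C)C(C)(C)C)C/C(O[Si](C)(C)C)=C\CC2)cc1
F2 | step 12 | lithium (1E,5Z,8R,9S)-9-[(tert-butyldimethylsilyl)oxy]-8-{3-[(tert-butyldimethylsilyl)oxy]prop-1-en-2-yl}-5-{[(4-methoxybenzyl)oxy]methyl}cyclodeca-1,5-dien-1-olate | COc1ccc(COC/C2=C\C[C@H](C(=C)CO[Si](C)(C)C(C)(C)C)[C@@H](O[Si](C)(C)C(C)(C)C)C/C([O-])=C\CC2)cc1.[Li+]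
F3 | step 9 | tert-butyl{[(1S,2R,4S)-4-{3-[(4-methoxybenzyl)oxy]prop-1-en-2-yl}-5-methylidene-2-{3-[(tert-butyldimethylsilyl)oxy]prop-1-en-2-yl}cyclohexyl]oxy}dimethylsilane | [C@H]1(C(=C)COCc2ccc(OC)cc2)C[C@H](C(=C)CO[Si](C)(C)C(C)(C)C)[C@@H](O[Si](C)(C)C(C)(C)C)CC1=C
F4 | step 9 | tert-butyl{[(3S,4R,6R,7S)-4-{3-[(4-methoxybenzyl)oxy]prop-1-en-2-yl}-6-{3-[(tert-butyldimethylsilyl)oxy]prop-1-en-2-yl}-1-oxaspiro[2.5]octan-7-yl]oxy}dimethylsilane | [C@H]1(C(=C)COCc2ccc(OC)cc2)C[C@H](C(=C)CO[Si](C)(C)C(C)(C)C)[C@@H](O[Si](C)(C)C(C)(C)C)C[C@]13OC3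
F5 | step 13 | methyl (1E,5Z,8R,9S)-9-[(tert-butyldimethylsilyl)oxy]-8-{3-[(tert-butyldimethylsilyl)oxy]prop-1-en-2-yl}-5-{[(4-methoxybenzyl)oxy]methyl}cyclodeca-1,5-diene-1-carboxylate | COc1ccc(COC/C2=C\C[C@H](C(=C)CO[Si](C)(C)C(C)(C)C)[C@@H](O[Si](C)(C)C(C)(C)C)C/C(C(=O)OC)=C\CC2)cc1
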